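## Retrosynthetic overview

- The butenolide C=C comes from loss of HCl from an α-chloro-α-methyl-γ-lactone, itself the Baeyer–Villiger ring expansion product of a 2-chloro-2-methyl-3-alkylcyclobutanone.
- That cyclobutanone is the only ring-forming event: a [2+2] cycloaddition of chloro(methyl)ketene to the terminal alkene of (S)-octadec-17-en-2-yl acetate sets all four lactone carbons and the ring methyl at once.
- The alkene acetate comes from (S)-propylene oxide (the bought stereocentre), opened at CH2 by a C15 alkenyl Grignard reagent and acetylated in the same flask.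
- The C15 alkenyl chloride comes from 11-bromoundec-1-ene and 1-bromo-4-chlorobutane by copper-catalysed coupling.
- Ring order: four-membered carbocycle first (step 3), expanded to the five-membered lactone (step 4), unsaturation last (step 5).

Assumption: 2-chloropropanoyl chloride is used as the racemate, and 11 and 12 are carried as mixtures of ring diastereomers, because both ring stereocentres become sp2 in step 5.

## Route

Step 1
Reactants: 1 11-bromoundec-1-ene; 2 1-bromo-4-chlorobutane
Product: 4 15-chloropentadec-1-ene, via undec-10-enylmagnesium bromide 3 (not isolated)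
Conditions: Mg, THF, 40 °C; then 2 (1.5 equiv), Li2CuCl4 (3 mol %), THF, −10 °C → rt
Reagents that add atoms: none
Why: Kochi-type copper-catalysed sp3–sp3 Grignard cross-coupling, in which the primary C–Br bond reacts far faster than the C–Cl bond, so the chain grows by four carbons and keeps a chloride handle; no stereocentre is involved.

Step 2
Reactants: 4 15-chloropentadec-1-ene; 5 (S)-propylene oxide
Product: 8 (S)-octadec-17-en-2-yl acetate, via pentadec-14-enylmagnesium chloride 6 (not isolated), via chloromagnesium (S)-octadec-17-en-2-olate 7 (not isolated)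
Conditions: Mg, I2 (cat.), THF, reflux; CuI (10 mol %), 5 (1.3 equiv), THF, −30 → 0 °C; then Ac2O (2.5 equiv), DMAP (cat.), 0 °C → rt; aq. NH4Cl
Reagents that add atoms: acetic anhydride, CC(=O)OC(C)=O
Why: Copper-catalysed SN2 opening of the epoxide at its unsubstituted CH2 by the Grignard reagent leaves the C–O stereocentre of 5 untouched, so the (S) configuration is carried over unchanged, and the magnesium alkoxide is O-acetylated in the same pot.

Step 3
Reactants: 8 (S)-octadec-17-en-2-yl acetate; 9 2-chloropropanoyl chloride
Product: 11 (2S)-16-(2-chloro-2-methyl-3-oxocyclobutyl)hexadecan-2-yl acetate (mixture of ring diastereomers), via chloro(methyl)ketene 10 (not isolated)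
Conditions: 9 (4 equiv), Et3N (4 equiv, slow addition over 8 h), cyclohexane, reflux
Reagents that add atoms: none
Why: Thermal [2+2] ketene–alkene cycloaddition in which the ketene carbonyl carbon bonds to the terminal CH2 and the Cl/Me-bearing carbon to the internal CH, giving the 2-chloro-2-methyl-3-alkylcyclobutanone; the two new ring stereocentres form uncontrolled, which does not matter because both are removed in step 5.

Step 4
Reactants: 11 (2S)-16-(2-chloro-2-methyl-3-oxocyclobutyl)hexadecan-2-yl acetate
Product: 12 (2S)-16-(4-chloro-4-methyl-5-oxooxolan-3-yl)hexadecan-2-yl acetate (mixture of ring diastereomers)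
Conditions: mCPBA (1.3 equiv), CH2Cl2, 0 °C → rt
Reagents that add atoms: mCPBA (3-chloroperoxybenzoic acid), OOC(=O)c1cccc(Cl)c1
Why: Baeyer–Villiger oxidation of the strained cyclobutanone, in which the electron-poor chlorine-bearing carbon migrates poorly, so the ring CH2 migrates and oxygen is inserted on the CH2 side to give the γ-lactone with O–CH2; existing stereocentres are unchanged.

Step 5
Reactants: 12 (2S)-16-(4-chloro-4-methyl-5-oxooxolan-3-yl)hexadecan-2-yl acetate
Product: 13 (2S)-16-(4-methyl-5-oxo-2,5-dihydrofuran-3-yl)hexadecan-2-yl acetate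
Conditions: LiBr (3 equiv), Li2CO3 (3 equiv), DMF, 110 °C
Reagents that add atoms: none
Why: Halide-promoted E2 dehydrochlorination of the tertiary α-chloro lactone, which should favour the conjugated, tetrasubstituted (Zaitsev) endocyclic alkene and removes both ring stereocentres, while the remote acetate stereocentre is not touched.

## Compound list

1 | 11-bromoundec-1-ene | BrCCCCCCCCCC=C | starting material
2 | 1-bromo-4-chlorobutane | ClCCCCBr | starting material
3 | undec-10-enylmagnesium bromide | Br[Mg]CCCCCCCCCC=C | intermediate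
4 | 15-chloropentadec-1-ene | ClCCCCCCCCCCCCCC=C | intermediate
5 | (S)-propylene oxide ((S)-2-methyloxirane) | C[C@H]1CO1 | starting material
6 | pentadec-14-enylmagnesium chloride | Cl[Mg]CCCCCCCCCCCCCC=C | intermediate
7 | chloromagnesium (S)-octadec-17-en-2-olate | Cl[Mg]O[C@@H](C)CCCCCCCCCCCCCCC=C | intermediate
8 | (S)-octadec-17-en-2-yl acetate | CC(=O)O[C@@H](C)CCCCCCCCCCCCCCC=C | intermediate
9 | 2-chloropropanoyl chloride (racemic) | CC(Cl)C(Cl)=O | starting material
10 | chloro(methyl)ketene (2-chloroprop-1-en-1-one) | CC(Cl)=C=O | intermediate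
11 | (2S)-16-(2-chloro-2-methyl-3-oxocyclobutyl)hexadecan-2-yl acetate, ring diastereomer mixture | CC(=O)O[C@@H](C)CCCCCCCCCCCCCCC1CC(=O)C1(C)Cl | intermediate
12 | (2S)-16-(4-chloro-4-methyl-5-oxooxolan-3-yl)hexadecan-2-yl acetate, ring diastereomer mixture | CC(=O)O[C@@H](C)CCCCCCCCCCCCCCC1COC(=O)C1(C)Cl | intermediate
13 | (2S)-16-(4-methyl-5-oxo-2,5-dihydrofuran-3-yl)hexadecan-2-yl acetate | CC(=O)O[C@@H](C)CCCCCCCCCCCCCCC1=C(C)C(=O)OC1 | target

## Step count and risks

Total steps: 5. Longest linear sequence: 5 steps (1 → 4 → 8 → 11 → 12 → 13).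

**Step 3 (ketene cycloaddition).** Chloro(methyl)ketene is only moderately electrophilic, and a monosubstituted unactivated alkene may be outrun by ketene dimerisation. The fallback sets out from 8 and carries the methyl in later instead of on the ketene.
- Dichloroketene (Cl3CCOCl, Zn(Cu), POCl3, Et2O, reflux), which adds reliably to 1-alkenes, gives the dichlorocyclobutanone (2S)-16-(2,2-dichloro-3-oxocyclobutyl)hexadecan-2-yl acetate F1.
- mCPBA in CH2Cl2 gives the dichlorolactone (2S)-16-(4,4-dichloro-5-oxooxolan-3-yl)hexadecan-2-yl acetate F2.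
- Et3N in CH2Cl2 removes HCl to give the chlorobutenolide (2S)-16-(4-chloro-5-oxo-2,5-dihydrofuran-3-yl)hexadecan-2-yl acetate F3.
- Suzuki–Miyaura methylation of the activated alkenyl chloride (trimethylboroxine, Pd(OAc)2, SPhos, K3PO4, toluene, 90 °C) comes back to the route at 13. This coupling is the least precedented operation of the fallback.

**Step 4 (Baeyer–Villiger regiochemistry).** If the tertiary C(Cl)Me carbon migrates instead of CH2, the product is a useless 5-chloro-5-methyl lactone. The fallback sets out from 8 and builds the butenolide without a four-membered ring.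
- Ketohydroxylation of the terminal alkene (RuCl3 cat., KHSO5 as 2KHSO5·KHSO4·K2SO4, NaHCO3, EtOAc/MeCN/H2O, rt) gives the hydroxy ketone (2S)-18-hydroxy-17-oxooctadecan-2-yl acetate F4.
- Esterification with 2-(diethoxyphosphoryl)propanoic acid (DCC, DMAP, CH2Cl2) gives the phosphonate ester (17S)-17-acetoxy-2-oxooctadecyl 2-(diethoxyphosphoryl)propanoate F5.
- Intramolecular Horner–Wadsworth–Emmons olefination (LiCl, DBU, MeCN, rt) closes the ring and comes back to the route at 13.

**Step 5 (direction of HCl loss).** The diastereomer of 12 with Cl cis to the ring C3–H has no anti-periplanar ring hydrogen and can eliminate toward the methyl group instead. The fallback sets out from 12 and accepts that outcome.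
- DBU in toluene at 80 °C completes the elimination, giving the α-methylene lactone (2S)-16-(4-methylidene-5-oxooxolan-3-yl)hexadecan-2-yl acetate F6 alongside 13.
- The unseparated mixture is then isomerised with RhCl3·3H2O (5 mol %) in EtOH at 70 °C, a metal-hydride addition–elimination that moves the exocyclic double bond into the ring, and comes back to the route at 13.

## Further compounds

F1 | step 3 | (2S)-16-(2,2-dichloro-3-oxocyclobutyl)hexadecan-2-yl acetate | CC(=O)O[C@@H](C)CCCCCCCCCCCCCCC1CC(=O)C1(Cl)Cl
F2 | step 3 | (2S)-16-(4,4-dichloro-5-oxooxolan-3-yl)hexadecan-2-yl acetate | CC(=O)O[C@@H](C)CCCCCCCCCCCCCCC1COC(=O)C1(Cl)Cl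
F3 | step 3 | (2S)-16-(4-chloro-5-oxo-2,5-dihydrofuran-3-yl)hexadecan-2-yl acetate | CC(=O)O[C@@H](C)CCCCCCCCCCCCCCC1=C(Cl)C(=O)OC1
F4 | step 4 | (2S)-18-hydroxy-17-oxooctadecan-2-yl acetate | CC(=O)O[C@@H](C)CCCCCCCCCCCCCCC(=O)CO
F5 | step 4 | (17S)-17-acetoxy-2-oxooctadecyl 2-(diethoxyphosphoryl)propanoate | CC(=O)O[C@@H](C)CCCCCCCCCCCCCCC(=O)COC(=O)C(C)P(=O)(OCC)OCC
F6 | step 5 | (2S)-16-(4-methylidene-5-oxooxolan-3-yl)hexadecan-2-yl acetate | CC(=O)O[C@@H](C)CCCCCCCCCCCCCCC1COC(=O)C1=C
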